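## Retrosynthetic overview

1. Target 19 ⇒ bridged triketone 17: the C1–C8 bond (ring B of the bicyclo[3.3.1]nonane) and the cyclopentane bond C12–C13 (with C15–OH) are made last, in one acid-triggered double cation closure.
2. 17 ⇒ 14: the C3 prenyl group replaces a C3 benzoyl group (retro-Claisen, then alkylation), so the two acyl-bearing ring carbons of the precursor can be identical.
3. 14 ⇒ 5 + 12 (key step): one-pot palladium dearomative C-allylation of the C_s-symmetric arene 5, then enantioselective desymmetrizing allylation that closes the seven-membered ring (C3–C11).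
4. 5 ⇒ phloroglucinol, benzoyl chloride, geranyl bromide; 12 ⇒ methacrolein + ethyl 2-(bromomethyl)acrylate.
5. Ring order: ring A (the arene) → seven-membered ring → cyclopentane → ring B of the bicyclo[3.3.1]nonane.

Labels used throughout: ring A = C1 (benzoyl carbon), C2, C3, C4, C5 (geranyl carbon), C9; C6 = CH2 on C5; C7; C8 = CMe2 carbon on C7; C10 = CH2 between C7 and C11; C11 = CH bound to C3; C12 = CMe2 carbon on C11; C14, C13, C15 = CH2, CH and CMe2 carbons of the C3 prenyl unit.

The ligand antipode in step 7 is defined as the one that gives the drawn enantiomer.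

## Route

Step 1
Reactants: 1 phloroglucinol; 2 benzoyl chloride (2.2 equiv)
Product: 3 2,4-dibenzoylphloroglucinol
Conditions: AlCl3 (4 equiv), PhNO2, 70 °C; aq. HCl work-up
Reagents that add atoms: none
Why: Double Friedel–Crafts acylation of the electron-rich triol stops at the 2,4-diacyl stage because each acyl group deactivates the ring; no stereocenter is formed.

Step 2
Reactants: 3 2,4-dibenzoylphloroglucinol; 4 geranyl bromide (1.0 equiv)
Product: 5 6-geranyl-2,4-dibenzoylphloroglucinol
Conditions: KOH (2 equiv, 10 % aq.), 0 to 23 °C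
Reagents that add atoms: none
Why: Classical aqueous-alkali C-alkylation of an acylphloroglucinol anion at its only free ring carbon; the E alkene is carried over from 4 and no stereocenter is formed.

Step 3
Reactants: 6 methacrolein; 7 ethyl 2-(bromomethyl)acrylate
Product: 9 3-methylidene-5-(prop-1-en-2-yl)oxolan-2-one (racemic), via hydroxy ester 8 (not isolated)
Conditions: Zn dust, THF/sat. aq. NH4Cl, 23 °C; then TsOH·H2O (5 mol %), CH2Cl2, 23 °C
Reagents that add atoms: none
Why: Zinc Barbier allylation (1,2-addition to the enal) followed by acid lactonization is the standard α-methylene-γ-butyrolactone synthesis; the one stereocenter is racemic and is erased in step 7.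

Step 4
Reactants: 9 3-methylidene-5-(prop-1-en-2-yl)oxolan-2-one
Product: 10 2,6-dimethyl-3-methylidenehept-6-ene-2,5-diol (racemic)
Conditions: MeLi (2.5 equiv), Et2O, −78 to 0 °C; aq. NH4Cl
Reagents that add atoms: methyllithium, [Li]C
Why: Double 1,2-addition of a hard organolithium to the lactone carbonyl (ester to tertiary alcohol) opens the ring; low temperature suppresses conjugate addition.

Step 5
Reactants: 10 2,6-dimethyl-3-methylidenehept-6-ene-2,5-diol
Product: 11 6-hydroxy-2,6-dimethyl-5-methylidenehept-1-en-3-yl acetate (racemic)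
Conditions: Ac2O (1.1 equiv), pyridine, 0 °C
Reagents that add atoms: acetic anhydride, CC(=O)OC(C)=O
Why: Acylation without a nucleophilic catalyst takes the secondary allylic alcohol and leaves the tertiary alcohol untouched (chemoselective esterification).

Step 6
Reactants: 11 6-hydroxy-2,6-dimethyl-5-methylidenehept-1-en-3-yl acetate
Product: 12 5-(bromomethyl)-2,6-dimethylhepta-1,5-dien-3-yl acetate (racemic)
Conditions: PBr3 (0.4 equiv), pyridine (cat.), Et2O, −20 °C
Reagents that add atoms: phosphorus tribromide, BrP(Br)Br
Why: Bromination of a tertiary allylic alcohol with allylic transposition (SN2′, as in linalool to geranyl bromide) gives the primary bromide on the tetrasubstituted alkene; the acetate survives.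

Step 7 (key step)
Reactants: 5 6-geranyl-2,4-dibenzoylphloroglucinol; 12 5-(bromomethyl)-2,6-dimethylhepta-1,5-dien-3-yl acetate (1.1 equiv)
Product: 14 C3-benzoyl bicyclo[4.3.1] triketone (C5 and C3 of ring A bridged on one face by C6H2–C7(=CMe2)–C10H2–C11H; isopropenyl on C11 anti to C4; C1 benzoyl enolized), via dearomatized C-allyl triketone 13 (not isolated)
Conditions: Pd2(dba)3·CHCl3 (5 mol %), DACH-phenyl Trost ligand (12 mol %; antipode chosen to give 14 as drawn), Cs2CO3 (2.5 equiv), THF (0.01 M), 0 °C then 45 °C
Reagents that add atoms: none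
Why: Proposed new method: zerovalent palladium ionizes the allylic bromide first and the phenoxide of 5 is C-allylated at its only non-acyl ring carbon by the CH2 terminus (known palladium dearomative prenylation of acylphloroglucinols), giving C_s-symmetric 13 with C6 axial on sp3 C5; on warming the allylic acetate ionizes, the π-allyl faces equilibrate through the η1-CH2 form, and one of the two enantiotopic benzoyl-bearing enolate carbons attacks C11 to close the seven-membered ring (O-allylation is reversible under palladium; attack at the CH2 terminus would need a nine-membered ring), so the chiral ligand sets C3, C5 and C11 together with isopropenyl pseudo-equatorial; the closest known reactions are the palladium dearomative conjunctive allylic annulation of acylphloroglucinols to bicyclo[3.3.1] cores and Trost desymmetrizing allylic alkylations.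

Step 8
Reactants: 14 C3-benzoyl bicyclo[4.3.1] triketone; 15 prenyl bromide (1.2 equiv)
Product: 17 C3-prenyl bicyclo[4.3.1] triketone, via debenzoylated C3–H enolate 16 (not isolated)
Conditions: NaOMe (2.2 equiv), MeOH/THF, 0 °C; then prenyl bromide, 0 to 23 °C
Reagents that add atoms: none
Why: Methoxide cleaves only the benzoyl on quaternary C3 (retro-Claisen of a non-enolizable 2-acyl-1,3-dione; the C1 benzoyl is protected as its enolate), and the resulting diketone enolate, the most basic carbon of the dianion, is C-alkylated by prenyl bromide from the only open face of the bridgehead, which keeps the C3 configuration.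

Step 9
Reactants: 17 C3-prenyl bicyclo[4.3.1] triketone
Product: 19 CNP0164095.2 (target), via tertiary formate 18 (not isolated)
Conditions: HCO2H, 23 °C; then Et3N, MeOH, 23 °C
Reagents that add atoms: formic acid, OC=O
Why: Proposed new method: protonation of the isopropenyl group gives the tertiary C12 cation, which is captured 5-exo by the prenyl alkene through a chair-like transition state (C15 centre trans to C10, setting C13) and the C15 cation is trapped as formate; reversible protonation of the C7=C8 alkene gives the C8 cation, and only the C7 epimer whose cation points into the cavity can be captured by the enol carbon C1, the last nucleophilic ring carbon, so C7 (H exo) and C1 are set under Curtin–Hammett control and ring B must close at the benzoyl carbon; the closest known reactions are formic-acid cation cyclizations of dearomatized acylphloroglucinols to bicyclo[3.3.1]nonanes and cation–olefin cyclopentannulations.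

## Compound list

1 | phloroglucinol (benzene-1,3,5-triol) | Oc1cc(O)cc(O)c1 | starting material
2 | benzoyl chloride | O=C(Cl)c1ccccc1 | starting material
3 | 2,4-dibenzoylphloroglucinol, (2,4,6-trihydroxy-1,3-phenylene)bis(phenylmethanone) | O=C(c1ccccc1)c1c(O)cc(O)c(C(=O)c2ccccc2)c1O | intermediate
4 | geranyl bromide, (2E)-1-bromo-3,7-dimethylocta-2,6-diene | CC(C)=CCC/C(C)=C/CBr | starting material
5 | 6-geranyl-2,4-dibenzoylphloroglucinol (E alkene; C_s-symmetric arene) | CC(C)=CCC/C(C)=C/Cc1c(O)c(C(=O)c2ccccc2)c(O)c(C(=O)c2ccccc2)c1O | intermediate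
6 | methacrolein (2-methylprop-2-enal) | CC(=C)C=O | starting material
7 | ethyl 2-(bromomethyl)acrylate | CCOC(=O)C(=C)CBr | starting material
8 | ethyl 4-hydroxy-5-methyl-2-methylidenehex-5-enoate (racemic; not isolated) | CCOC(=O)C(=C)CC(O)C(C)=C | intermediate
9 | 3-methylidene-5-(prop-1-en-2-yl)oxolan-2-one (racemic) | C=C1CC(C(C)=C)OC1=O | intermediate
10 | 2,6-dimethyl-3-methylidenehept-6-ene-2,5-diol (racemic) | CC(=C)C(O)CC(=C)C(C)(C)O | intermediate
11 | 6-hydroxy-2,6-dimethyl-5-methylidenehept-1-en-3-yl acetate (racemic) | CC(=C)C(OC(C)=O)CC(=C)C(C)(C)O | intermediate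
12 | 5-(bromomethyl)-2,6-dimethylhepta-1,5-dien-3-yl acetate (racemic) | CC(=C)C(OC(C)=O)CC(CBr)=C(C)C | intermediate
13 | 2,4-dibenzoyl-6-geranyl-6-[4-acetoxy-5-methyl-2-(propan-2-ylidene)hex-5-enyl]cyclohexane-1,3,5-trione, dienol form (racemic at the acetate carbon; not isolated) | CC(C)=CCC/C(C)=C/CC1(CC(CC(OC(C)=O)C(C)=C)=C(C)C)C(=O)C(C(=O)c2ccccc2)=C(O)C(C(=O)c2ccccc2)=C1O | intermediate
14 | C3-benzoyl bicyclo[4.3.1] triketone: ring A with enolized C1 benzoyl, quaternary C3 (benzoyl) and C5 (geranyl) bridged on one face by C6H2–C7(=CMe2)–C10H2–C11H, isopropenyl on C11 anti to C4; single enantiomer, C3, C5 and C11 as in the target | CC(C)=CCC/C(C)=C/C[C@@]12CC(=C(C)C)C[C@H](C(C)=C)[C@@](C(=O)c3ccccc3)(C1=O)C(=O)C(C(=O)c1ccccc1)=C2O | intermediate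
15 | prenyl bromide (1-bromo-3-methylbut-2-ene) | CC(C)=CCBr | starting material
16 | debenzoylated bicyclo[4.3.1] triketone with C3–H (present as its disodium enolate; not isolated) | CC(C)=CCC/C(C)=C/C[C@@]12CC(=C(C)C)C[C@H](C(C)=C)[C@@H](C1=O)C(=O)C(C(=O)c1ccccc1)=C2O | intermediate
17 | C3-prenyl bicyclo[4.3.1] triketone: as 14 but with prenyl in place of the C3 benzoyl | CC(C)=CCC/C(C)=C/C[C@@]12CC(=C(C)C)C[C@H](C(C)=C)[C@@](CC=C(C)C)(C1=O)C(=O)C(C(=O)c1ccccc1)=C2O | intermediate
18 | C15 formate ester of the target (not isolated) | CC(C)=CCC/C(C)=C/C[C@@]12C[C@H]3C[C@@H]4C(C)(C)[C@@H](C(C)(C)OC=O)C[C@]4(C1=O)C(=O)[C@@](C(=O)c1ccccc1)(C2=O)C3(C)C | intermediate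
19 | CNP0164095.2: (1S,3S,5R,7R,11R,13S)-1-benzoyl-5-geranyl-8,8,12,12-tetramethyl-13-(2-hydroxypropan-2-yl) homoadamantane-type trione in the labels above (bonds C1–C8, C3–C11, C12–C13; ketones at C2, C4, C9; H on C7 exo; C15 group cis to H on C11) | CC(C)=CCC/C(C)=C/C[C@@]12C[C@H]3C[C@@H]4C(C)(C)[C@@H](C(C)(C)O)C[C@]4(C1=O)C(=O)[C@@](C(=O)c1ccccc1)(C2=O)C3(C)C | target

## Step count and risk

Total step count: 9. Longest linear sequence: 7 (steps 3 to 9).

Steps most likely to fail:

Step 7. The benzoyl-bearing carbon is a hindered, weakly nucleophilic centre and must attack the substituted allyl terminus; enantio- and diastereocontrol are untested. Fallback, setting out from 5 and 12 and coming back at 14: alkylate 5 with 12 without palladium (K2CO3, acetone, 23 °C) and isolate 13; methanolysis (K2CO3, MeOH, 0 °C) gives the secondary allylic alcohol F1; PBr3 converts it with allylic transposition into the primary (E)-allylic bromide F2; the ring is then closed by an ion-pair-controlled intramolecular SN2′ C-alkylation under chiral phase-transfer catalysis (N-(9-anthracenylmethyl)cinchonidinium or -cinchoninium bromide 10 mol %, whichever delivers the drawn enantiomer; CsOH·H2O, toluene, −40 °C), which gives 14 without a metal π-allyl.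

Step 9. The C12 and C8 cations may be intercepted by the geranyl alkenes, C1 may attack C12 instead of C8, or a hydride shift may lead to closure at C7. Fallback, setting out from 17 and coming back at 19: build the cyclopentane first by radical chemistry. Fe(acac)3 (30 mol %), PhSiH3, O2 (1 atm), EtOH, 0 °C, then PPh3: hydrogen-atom transfer to the 1,1-disubstituted isopropenyl group gives the tertiary C12 radical, 5-exo cyclization onto the prenyl alkene and trapping by O2 give the cyclopentane tertiary alcohol F3 with the C7=C8 alkene intact. TfOH (5 mol %) in CH2Cl2 at −20 °C then closes only C1–C8 to give 19.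

Step 8. Methoxide may open ring A at C4 instead of cleaving the benzoyl group, or prenyl bromide may alkylate oxygen or C1. Fallback, setting out from 14 and coming back at 17: treat 14 with Pd(PPh3)4 (5 mol %), allyl methyl carbonate and NaH (1 equiv) in THF at 40 °C; the methoxide released on ionization cleaves the C3 benzoyl and the enolate is allylated by π-allylpalladium, with O-allylation reversible (deacylative allylation), to give the C3-allyl bicyclo[4.3.1] triketone F4. Cross-metathesis with 2-methylbut-2-ene (second-generation Hoveyda–Grubbs catalyst, CH2Cl2, 40 °C) turns allyl into prenyl and gives 17.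

## Further compounds

F1 | step 7 | 2,4-dibenzoyl-6-geranyl-6-[4-hydroxy-5-methyl-2-(propan-2-ylidene)hex-5-enyl]cyclohexane-1,3,5-trione, dienol form (racemic) | CC(C)=CCC/C(C)=C/CC1(CC(CC(O)C(C)=C)=C(C)C)C(=O)C(C(=O)c2ccccc2)=C(O)C(C(=O)c2ccccc2)=C1O
F2 | step 7 | 2,4-dibenzoyl-6-geranyl-6-[(4E)-6-bromo-5-methyl-2-(propan-2-ylidene)hex-4-enyl]cyclohexane-1,3,5-trione, dienol form | CC(C)=CCC/C(C)=C/CC1(CC(C/C=C(\C)CBr)=C(C)C)C(=O)C(C(=O)c2ccccc2)=C(O)C(C(=O)c2ccccc2)=C1O
F3 | step 9 | cyclopentane-fused bicyclo[4.3.1] triketone with C12–C13 bond and C15–OH, C7=C8 alkene and C1 enol intact (C3, C5, C11, C13 as in the target) | CC(C)=CCC/C(C)=C/C[C@@]12CC(=C(C)C)C[C@@H]3C(C)(C)[C@@H](C(C)(C)O)C[C@]3(C1=O)C(=O)C(C(=O)c1ccccc1)=C2O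
F4 | step 8 | C3-allyl bicyclo[4.3.1] triketone (as 17 with allyl in place of prenyl) | CC(C)=CCC/C(C)=C/C[C@@]12CC(=C(C)C)C[C@H](C(C)=C)[C@@](CC=C)(C1=O)C(=O)C(C(=O)c1ccccc1)=C2O
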